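## Structural features

Target 14 consists of two (−)-epicatechin 3-O-gallate units: the upper unit is the chroman formed by rings A and C with catechol ring B on C2, the lower unit is the chroman formed by rings D and F with catechol ring E on C2′, and each O3 carries a 3,4,5-trihydroxybenzoyl group. The two units are held together by a single bond from the sp3 carbon C4 of ring C to the aromatic carbon C8′ of ring D. Ring C carries three contiguous stereocentres, C2 (R), C3 (R) and C4 (R), arranged 2,3-cis and 3,4-trans (4β), and ring F carries two adjacent ones, C2′ (R) and C3′ (R), cis to each other. Fragile are the fourteen free phenols (air oxidation), the C4–C8′ bond (acid heterolysis, because C4 is benzylic to the tri-oxygenated ring A and ring D is readily ipso-protonated), the two esters (base, acyl migration) and the benzylic ethers C2–O1 and C2′–O1′ (epimerisation by ring opening). The real difficulty is to form C4–C8′ at the right carbon of ring D and on the β face, while the lower unit ends up 2,3-cis with an oxygen at C3′ that can still be acylated. The key step exploits that C4′ is an unsubstituted methylene lying between C3′ and C4a′, the only free carbon of ring D ortho to O1′. Ring F (O1′, C2′, C3′, C4′, C4a′, C8a′) can therefore be closed last through the C4′–C4a′ bond, from an aryl ether in which C2′ and C3′ are already fixed.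

## Logic of the disconnections

14 ⇒ 13. The fourteen phenolic O–CH2Ph bonds are cut. Free phenols make every intermediate oxidisable and C-nucleophilic, so they are masked by one group that leaves in a single neutral operation. The gain is that all earlier chemistry deals with neutral, chromatographable compounds. The forward step must spare two esters, the C4–C8′ bond and the two benzylic ring ethers.

13 ⇒ 12 + 4. The C3′O–C(=O) ester bond is cut. The key step leaves exactly one free hydroxyl, at C3′, so the second acyl group needs no protecting-group step and is brought in as 4. The gain is that the lower unit needs no ester before the ring closure. The forward step must acylate a hindered axial secondary alcohol.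

12 ⇒ 11 (key). The C4′–C4a′ bond is cut and the C3′ oxygen is reconnected to C4′ as an oxirane. C4′ carries no stereochemical information and C4a′ is the one free carbon of ring D ortho to O1′. The gain is that the lower unit shrinks to a three-carbon epoxy ether on a phenol oxygen, and a C8′ versus C6′ choice on a complete flavan never arises. The forward step must open the oxirane at its primary carbon (6-endo) under acid mild enough for the C4–C8′ bond and the benzylic C2′–O1′ ether.

11 ⇒ 7 + 10. The O1′–C2′ ether bond is cut. This joins a phenol and a secondary benzylic alcohol convergently and sets C2′ by inversion, so the readily made erythro alcohol gives the threo ether that leads to a cis ring. The forward step must be a clean SN2 displacement at an electron-rich benzylic carbon by an ortho-substituted phenol, with the oxirane left intact.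

10 ⇒ 9 ⇒ 8. The two C–O bonds of the oxirane are cut (oxygen transfer to a terminal alkene), then the C2′–C3′ bond (vinyl anion plus aldehyde). One reagent-controlled operation resolves the carbinol and chooses the alkene face. The gain is the achiral 8. The forward step needs a useful rate difference between the enantiomers of 9 and must not destroy an acid-sensitive benzylic epoxy alcohol.

7 ⇒ 5 + 6. The C4–C8′ bond is cut. C4 gives a cation stabilised by the ring A oxygens, and 6 has only one kind of carbon ortho to its hydroxyl. The gain is that ring D becomes a simple symmetrical phenol. The forward step must attack the β face (trans to the C3 ester), at a carbon ortho and not para to the hydroxyl, and only once.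

5 ⇒ 3 + 4, then 3 ⇒ 2 ⇒ 1. The C3O–C(=O) ester bond is cut (a second use of 4), then the C4–O bond (retro-oxidation of the C4 methylene), then four O–benzyl bonds. C2 and C3 of the upper unit then come from the chiral pool. No galloyl ester with free phenols ever meets an alkylating base, and the C4–H oxidation runs on the free alcohol, where no neighbouring acyloxy group retards it. The forward steps need O-benzylation without C-alkylation, oxidation at C4 only, and acylation of an axial hydroxyl flanked by two substituents.

## Other disconnections considered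

Alternative 1: The cut runs through ring A of the upper unit, at C4a–C8a and C5–C6.
- **Forward key step:** Siloxyalkyne A1, which already carries the C4 stereocentre, the complete lower unit and the styryl arm, would be heated with cyclobutenone A2. Ring opening of A2, [2+2] addition to the alkyne, a second ring opening and a six-electron closure would give phenol A3, free at the future O1.
- **In favour:** The interflavan carbon is set before ring A exists, so no Lewis acid ever meets a C4–C8′ bond. The three ring A oxygens emerge regiodefined and differentiated (free phenol, silyl, benzyl).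
- **Against it here:** The C4 centre of A1 must be made enantioselectively as a branched propargylic carbon and must survive heating. Ring C is still open in A3, so an asymmetric oxidation of the styrene, an O1–C2 closure with control of C2 and C3 relative to C4, silyl/benzyl exchanges and two esterifications would follow.
- **Comparison:** On regiocontrol of the aromatic substitution pattern it is better than the chosen plan, whose step 4 depends on ortho over para attack. On mildness of the key step (pericyclic, neutral) it is also better. On stereochemistry it is weaker, because C2 and C3 no longer come from the chiral pool. On step economy it is clearly longer than ten steps. The two plans are equal in taking one flavan unit from the chiral pool.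

Alternative 2: The cut is the C3′=C4′ double bond of a 3-methoxy-2H-chromene, so ring F is again closed last on a C4–C8′-linked precursor.
- **Forward key step:** The second-generation Grubbs catalyst would join the vinyl group on C4a′ and the 1-methoxyvinyl group on C2′ of diene A4 to give A5. Hydrolysis of the enol ether and hydride reduction of the C3′ carbonyl would then give the cis alcohol.
- **In favour:** The closure is neutral and has no 5-exo/6-endo question; on both points it is better than the chosen key step. It is equal in strategy (ring F last, O3′ left for late acylation).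
- **Against it here:** Enol ether olefins are slow metathesis partners (stabilised alkoxycarbene, 1,1-disubstitution). After hydrolysis C2′–H is α to a ketone and benzylic, so C2′ may epimerise. C3′ has to be created anew by a diastereoselective reduction, whereas the chosen plan carries it through untouched. A vinyl group must first be placed regioselectively on C4a′, and the upper O3 is silylated in A4, so both gallates come late.
- **Comparison:** Mechanistically gentler, stereochemically less secure, and longer by several steps.

Alternative 3: The cut runs through ring C of the upper unit, at O1–C2 and C3–C4.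
- **Forward key step:** Benzhydrol A6, which already bears the lower unit, would lose water to ortho-quinone methide A7. A7 would add (Z)-styrylsilane A8 as a heterodiene to give A9. The silicon on C3 of A9 is a masked hydroxyl (Tamao–Fleming oxidation with retention).
- **In favour:** It forms two bonds, one ring and three stereocentres in one step, against one bond and no stereocentre for the chosen key step; on convergence it is the better plan. The cis olefin of A8 maps onto 2,3-cis, and silicon plus aryl direct the regiochemistry.
- **Against it here:** A7 is flat, and only the remote C2′ and C3′ centres could bias its faces, so the absolute sense of C2, C3 and C4 relative to the lower unit is not secured. The 3,4-trans relation rests on an endo/exo preference. A methide stabilised by a tri-oxygenated aryl group is a weak electrophile and A8 only a moderate dienophile. The acid needed to release A7 threatens the same benzylic bonds as in the chosen plan.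
- **Comparison:** Equal in protecting-group scheme and in the last two operations (acylation, hydrogenolysis). On paper the step count is similar or slightly lower. The chosen plan is safer in stereochemistry, since every centre comes from the chiral pool or from a reagent-controlled step.

Key step: step 8

Remark 1: compounds 4, 6 and 8 are taken as catalogue compounds; if not to hand, each is one or two routine O-benzylations from gallic acid, phloroglucinol and 3,4-dihydroxybenzaldehyde.

Remark 2: a centre-by-centre check shows that the (2R,3R,4β) upper unit and the (R)-carbinol, (2R)-oxirane threo side chain of 11 map unchanged onto (2R,3R,4R)/(2′R,3′R) of 12 and 14, so neither structure of the key-step pair needs correction. The epoxy alcohol required is therefore the erythro isomer with (S)-carbinol and (2R)-oxirane. By the Sharpless face rule, L-(+)-DIPT should deliver it from the fast-reacting (R)-carbinol.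

Remark 3: design choices beyond the bare disconnection are these. The upper unit starts from (−)-epicatechin and receives its gallate after benzylation and C4 oxidation. Ring D is brought in as the free phenol, so no deprotection precedes step 7. The C3 gallate serves as a participating group for the 4β arylation. The Lewis acid of the key step is used in substoichiometric amount at −78 °C.

Step 1
Reactants: 1 (−)-epicatechin
Product: 2 5,7,3′,4′-tetra-O-benzyl-(−)-epicatechin
Conditions: BnBr (4.4 equiv), K2CO3 (5 equiv), DMF, 0 °C to rt, argon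
Reagents that add atoms: benzyl bromide BrCc1ccccc1
Why: Williamson etherification: the carbonate base deprotonates only the four phenols, so the secondary C3 alcohol stays free; working cold and oxygen-free limits C-benzylation of ring A and base-induced epimerisation at C2.

Step 2
Reactants: 2 5,7,3′,4′-tetra-O-benzyl-(−)-epicatechin
Product: 3 4β-(2-ethoxyethoxy)-5,7,3′,4′-tetra-O-benzyl-(−)-epicatechin (2,3-cis-3,4-trans)
Conditions: DDQ (2 equiv), 2-ethoxyethanol (5 equiv), CH2Cl2, rt
Reagents that add atoms: 2-ethoxyethanol CCOCCO
Why: DDQ benzylic oxidation: hydride is removed from C4, the only C–H whose cation is stabilised by O1, O5 and O7 of ring A, and the alcohol should capture the cation trans to the C3 hydroxyl. The C4 configuration is erased again in step 4, so its purity does not matter.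

Step 3
Reactants: 3 4β-(2-ethoxyethoxy)-5,7,3′,4′-tetra-O-benzyl-(−)-epicatechin; 4 3,4,5-tris(benzyloxy)benzoic acid
Product: 5 4β-(2-ethoxyethoxy)-5,7,3′,4′-tetra-O-benzyl-(−)-epicatechin 3-O-[3,4,5-tris(benzyloxy)benzoate]
Conditions: 4 (1.5 equiv), DCC (1.5 equiv), DMAP (0.5 equiv), CH2Cl2, rt
Reagents that add atoms: none
Why: Steglich esterification: acyl transfer through the acylpyridinium should reach the axial C3 hydroxyl, and the non-acidic medium leaves the acid-labile C4 ether alone; only the O–acyl bond forms, so C3 is untouched.

Step 4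
Reactants: 5 4β-(2-ethoxyethoxy)-5,7,3′,4′-tetra-O-benzyl-(−)-epicatechin 3-O-[3,4,5-tris(benzyloxy)benzoate]; 6 3,5-bis(benzyloxy)phenol
Product: 7 4β-[2,4-bis(benzyloxy)-6-hydroxyphenyl]-5,7,3′,4′-tetra-O-benzyl-(−)-epicatechin 3-O-[3,4,5-tris(benzyloxy)benzoate] (2,3-cis-3,4-trans)
Conditions: 6 (3 equiv), TMSOTf (0.2 equiv), CH2Cl2, −78 to −40 °C; Et3N quench
Reagents that add atoms: none
Why: Lewis acid-promoted Friedel–Crafts arylation of a C4-activated flavan: TMSOTf ionises the C4 ether, and the cation, bridged or shielded on the α face by the axial C3 aroyloxy group, should be attacked on the β face, which sets C4 trans to C3–O. Phenol 6 should react at a carbon ortho to its hydroxyl, because there are two such equivalent sites, they are less hindered than the carbon between the two benzyloxy groups, and any aryl ether formed first can reach them by O-to-C migration.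

Step 5
Reactants: 8 3,4-bis(benzyloxy)benzaldehyde
Product: 9 rac-1-[3,4-bis(benzyloxy)phenyl]prop-2-en-1-ol
Conditions: CH2=CHMgBr (1.2 equiv), THF, −78 to 0 °C; then H2O
Reagents that add atoms: vinylmagnesium bromide C=C[Mg]Br
Why: Grignard 1,2-addition to an aromatic aldehyde gives the racemic secondary allylic alcohol needed for the resolution.

Step 6
Reactants: 9 rac-1-[3,4-bis(benzyloxy)phenyl]prop-2-en-1-ol
Product: 10 (S)-[3,4-bis(benzyloxy)phenyl][(2R)-oxiran-2-yl]methanol (erythro)
Conditions: Ti(OiPr)4 (0.2 equiv), L-(+)-DIPT (0.24 equiv), TBHP (0.45 equiv), 4 Å MS, CH2Cl2, −20 °C, stopped near 45% conversion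
Reagents that add atoms: tert-butyl hydroperoxide CC(C)(C)OO
Why: Sharpless kinetic resolution: with L-(+)-DIPT the (R)-carbinol should be epoxidised fast, on the face that gives the erythro epoxy alcohol, so the oxirane CH (future C3′, R) is set by the reagent; stopping below half conversion favours the enantiomeric purity of the epoxide. The carbinol centre is unchanged in space but is named S in 10 because the oxirane carbon now outranks the aryl group; the slow (S)-alcohol is separated.

Step 7
Reactants: 7 4β-[2,4-bis(benzyloxy)-6-hydroxyphenyl]-5,7,3′,4′-tetra-O-benzyl-(−)-epicatechin 3-O-[3,4,5-tris(benzyloxy)benzoate]; 10 (S)-[3,4-bis(benzyloxy)phenyl][(2R)-oxiran-2-yl]methanol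
Product: 11 4β-{2,4-bis(benzyloxy)-6-[(R)-[3,4-bis(benzyloxy)phenyl][(2R)-oxiran-2-yl]methoxy]phenyl}-5,7,3′,4′-tetra-O-benzyl-(−)-epicatechin 3-O-[3,4,5-tris(benzyloxy)benzoate] (threo epoxy ether)
Conditions: 10 (1.5 equiv), PPh3 (2 equiv), DIAD (2 equiv), toluene, 0 °C to rt
Reagents that add atoms: none
Why: Mitsunobu etherification: the phenoxide displaces the oxyphosphonium of the secondary benzylic alcohol by SN2 with inversion, turning the (S)-carbinol into the (R)-ether carbon (future C2′) and the erythro alcohol into the threo ether. The adjacent electron-withdrawing oxirane and the non-polar solvent should disfavour ionisation.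

Step 8
Reactants: 11 threo epoxy ether (4β-{2,4-bis(benzyloxy)-6-[(R)-[3,4-bis(benzyloxy)phenyl][(2R)-oxiran-2-yl]methoxy]phenyl}-5,7,3′,4′-tetra-O-benzyl-(−)-epicatechin 3-O-[3,4,5-tris(benzyloxy)benzoate])
Product: 12 perbenzylated 3-O-galloylprocyanidin B2 with free C3′ hydroxyl (upper unit 2R,3R,4R; lower unit 2R,3R)
Conditions: BF3·OEt2 (0.3 equiv), CH2Cl2, −78 °C; Et3N quench at −78 °C
Reagents that add atoms: none
Why: BF3 binds the oxirane oxygen of 11, and C4a′ of ring D attacks the primary carbon C4′ in an SN2-like step with backside displacement of the borate oxygen; C4a′ is the only unsubstituted carbon ortho to O1′ and is activated by three oxygens (ortho O1′, ortho C5′–OBn, para C7′–OBn). Loss of the C4a′ proton restores ring D and the quench frees the C3′ hydroxyl, so the step is an isomerisation. The closest known reaction type is the Lewis acid-promoted intramolecular Friedel–Crafts cyclisation of aryl glycidyl ethers to chroman-3-ols. Ring F closes in the 6-endo-tet mode, both oxirane carbons ending in the ring. The 5-exo attack at C3′ is disfavoured because C3′ is secondary, is inductively deactivated by the C2′–O bond, and is poorly placed for backside attack by the ring π face through the short tether. No stereocentre is created: C2′ is not involved and C3′ keeps its oxygen, so the threo chain (R-carbinol ether, 2R-oxirane) becomes the (2′R,3′R) cis ring, and C2, C3 and C4 are spectators. The step needs 6-endo over 5-exo opening, and epoxide activation over heterolysis of the C4–C8′ bond or of the benzylic C2′–O1′ ether. The strained oxirane is the most basic and most easily opened site, and the very electron-rich ring D should let the closure run at −78 °C with a substoichiometric amount of BF3, conditions under which the other two bonds should not ionise.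

Step 9
Reactants: 12 perbenzylated 3-O-galloylprocyanidin B2 with free C3′ hydroxyl; 4 3,4,5-tris(benzyloxy)benzoic acid
Product: 13 tetradeca-O-benzyl-3,3′-di-O-galloylprocyanidin B2
Conditions: 4 (3 equiv), DCC (3 equiv), DMAP (1 equiv), CH2Cl2, rt
Reagents that add atoms: none
Why: Steglich esterification of the only free hydroxyl; acyl transfer through the acylpyridinium should tolerate the hindered axial C3′–OH, and only the O–acyl bond forms, so C3′ is untouched.

Step 10
Reactants: 13 tetradeca-O-benzyl-3,3′-di-O-galloylprocyanidin B2
Product: 14 3,3′-di-O-galloylprocyanidin B2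
Conditions: H2 (1 atm), Pd(OH)2/C, THF/MeOH/H2O, rt; filtration, lyophilisation
Reagents that add atoms: none
Why: Catalytic hydrogenolysis of the fourteen aryl benzyl ethers under neutral conditions; aryl benzyl ethers cleave much faster than the ring C2–O1 ethers or the C4–C8′ bond, and the esters are inert, so all five stereocentres should be retained.

Compound list

1 | (−)-epicatechin, (2R,3R) | O[C@@H]1Cc2c(O)cc(O)cc2O[C@@H]1c1ccc(O)c(O)c1 | starting material
2 | 5,7,3′,4′-tetra-O-benzyl-(−)-epicatechin, (2R,3R) | O[C@@H]1Cc2c(OCc3ccccc3)cc(OCc3ccccc3)cc2O[C@@H]1c1ccc(OCc2ccccc2)c(OCc2ccccc2)c1 | intermediate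
3 | 4β-(2-ethoxyethoxy)-5,7,3′,4′-tetra-O-benzyl-(−)-epicatechin (2,3-cis-3,4-trans; C2 and C3 as in 2) | O[C@@H]1[C@@H](OCCOCC)c2c(OCc3ccccc3)cc(OCc3ccccc3)cc2O[C@@H]1c1ccc(OCc2ccccc2)c(OCc2ccccc2)c1 | intermediate
4 | 3,4,5-tris(benzyloxy)benzoic acid | OC(=O)c1cc(OCc2ccccc2)c(OCc2ccccc2)c(OCc2ccccc2)c1 | starting material
5 | 4β-(2-ethoxyethoxy)-5,7,3′,4′-tetra-O-benzyl-(−)-epicatechin 3-O-[3,4,5-tris(benzyloxy)benzoate] (2,3-cis-3,4-trans) | O=C(O[C@@H]1[C@@H](OCCOCC)c2c(OCc3ccccc3)cc(OCc3ccccc3)cc2O[C@@H]1c1ccc(OCc2ccccc2)c(OCc2ccccc2)c1)c1cc(OCc2ccccc2)c(OCc2ccccc2)c(OCc2ccccc2)c1 | intermediate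
6 | 3,5-bis(benzyloxy)phenol | Oc1cc(OCc2ccccc2)cc(OCc2ccccc2)c1 | starting material
7 | 4β-[2,4-bis(benzyloxy)-6-hydroxyphenyl]-5,7,3′,4′-tetra-O-benzyl-(−)-epicatechin 3-O-[3,4,5-tris(benzyloxy)benzoate] (2,3-cis-3,4-trans) | O=C(O[C@@H]1[C@@H](c2c(OCc4ccccc4)cc(OCc4ccccc4)cc2O)c2c(OCc3ccccc3)cc(OCc3ccccc3)cc2O[C@@H]1c1ccc(OCc2ccccc2)c(OCc2ccccc2)c1)c1cc(OCc2ccccc2)c(OCc2ccccc2)c(OCc2ccccc2)c1 | intermediate
8 | 3,4-bis(benzyloxy)benzaldehyde | O=Cc1ccc(OCc2ccccc2)c(OCc2ccccc2)c1 | starting material
9 | rac-1-[3,4-bis(benzyloxy)phenyl]prop-2-en-1-ol | OC(C=C)c1ccc(OCc2ccccc2)c(OCc2ccccc2)c1 | intermediate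
10 | (S)-[3,4-bis(benzyloxy)phenyl][(2R)-oxiran-2-yl]methanol (erythro) | O[C@@H](c1ccc(OCc2ccccc2)c(OCc2ccccc2)c1)[C@H]1CO1 | intermediate
11 | 4β-{2,4-bis(benzyloxy)-6-[(R)-[3,4-bis(benzyloxy)phenyl][(2R)-oxiran-2-yl]methoxy]phenyl}-5,7,3′,4′-tetra-O-benzyl-(−)-epicatechin 3-O-[3,4,5-tris(benzyloxy)benzoate] (threo epoxy ether) | O=C(O[C@@H]1[C@@H](c2c(OCc4ccccc4)cc(OCc4ccccc4)cc2O[C@H](c4ccc(OCc5ccccc5)c(OCc5ccccc5)c4)[C@H]3CO3)c2c(OCc3ccccc3)cc(OCc3ccccc3)cc2O[C@@H]1c1ccc(OCc2ccccc2)c(OCc2ccccc2)c1)c1cc(OCc2ccccc2)c(OCc2ccccc2)c(OCc2ccccc2)c1 | intermediate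
12 | perbenzylated 3-O-galloylprocyanidin B2 with free C3′ hydroxyl (upper unit 2R,3R,4R; lower unit 2R,3R) | O=C(O[C@@H]1[C@@H](c2c(OCc4ccccc4)cc(OCc4ccccc4)c3c2O[C@H](c4ccc(OCc5ccccc5)c(OCc5ccccc5)c4)[C@H](O)C3)c2c(OCc3ccccc3)cc(OCc3ccccc3)cc2O[C@@H]1c1ccc(OCc2ccccc2)c(OCc2ccccc2)c1)c1cc(OCc2ccccc2)c(OCc2ccccc2)c(OCc2ccccc2)c1 | intermediate
13 | tetradeca-O-benzyl-3,3′-di-O-galloylprocyanidin B2 | O=C(O[C@@H]1[C@@H](c2c(OCc4ccccc4)cc(OCc4ccccc4)c3c2O[C@H](c4ccc(OCc5ccccc5)c(OCc5ccccc5)c4)[C@H](OC(=O)c4cc(OCc5ccccc5)c(OCc5ccccc5)c(OCc5ccccc5)c4)C3)c2c(OCc3ccccc3)cc(OCc3ccccc3)cc2O[C@@H]1c1ccc(OCc2ccccc2)c(OCc2ccccc2)c1)c1cc(OCc2ccccc2)c(OCc2ccccc2)c(OCc2ccccc2)c1 | intermediate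
14 | 3,3′-di-O-galloylprocyanidin B2 | O=C(O[C@@H]1[C@@H](c2c(O)cc(O)c3c2O[C@H](c2ccc(O)c(O)c2)[C@H](OC(=O)c2cc(O)c(O)c(O)c2)C3)c2c(O)cc(O)cc2O[C@@H]1c1ccc(O)c(O)c1)c1cc(O)c(O)c(O)c1 | target

Total step count: 10. Longest linear sequence: 8 steps (1, 2, 3, 4, 7, 8, 9, 10) from 1; the branch from 8 (steps 5 and 6) joins at step 7.

Steps least certain to work

Step 8 (key step). The most likely failures are acid-induced heterolysis of the C4–C8′ bond, or ionisation of the electron-rich benzylic C2′–O1′ ether (epimerisation at C2′ or aryl migration) before ring closure, because all three sites respond to the same Lewis acid. Lesser risks are partial 5-exo opening and capture of the activated oxirane by ring E to give an indane. Fallback: set out from 2 and 5 and unite them directly (2 in excess, TMSOTf, CH2Cl2, −78 °C). C8 of the intact flavan 2 should attack the C4 cation from 5 on the β face, and the sequence comes back to the route at 12, bypassing steps 4 to 8. The lower unit is then taken whole from the chiral pool instead of being closed through the epoxide.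

Step 7. The likely failures are loss of stereochemical integrity at the future C2′ through partial ionisation of the activated benzylic oxyphosphonium, and slow coupling because the phenol of 7 is flanked by the bulky flavanyl group. Fallback: set out from 2 and esterify it with 4 (DCC, DMAP, CH2Cl2) to 5,7,3′,4′-tetra-O-benzyl-(−)-epicatechin 3-O-[3,4,5-tris(benzyloxy)benzoate] F1. Then couple F1 (in excess) with 5 under TMSOTf at −78 °C; this comes back to the route at 13. No ether bond is made at a benzylic centre, and the hindered acylation of step 9 is avoided as well, because the lower unit arrives with its gallate in place.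

Step 4. The likely failures are leakage of the arylation to the carbon para to the hydroxyl (between the two benzyloxy groups) and a second alkylation of the very electron-rich ring D. Fallback: set out from 6 and brominate para to the hydroxyl (Bu4NBr3, CH2Cl2/MeOH, 0 °C) to 4-bromo-3,5-bis(benzyloxy)phenol F2, in which only the two equivalent ortho carbons remain free. Couple F2 with 5 (TMSOTf, −78 °C) to the 4β-[3-bromo-2,4-bis(benzyloxy)-6-hydroxyphenyl] analogue of 7 F3, and remove the blocking bromine with Bu3SnH/AIBN (toluene, 90 °C); this comes back to the route at 7.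

Step 6. The likely failures are an insufficient rate difference between the enantiomers of an aryl vinyl carbinol with an unsubstituted vinyl group, and Lewis acid-induced opening of the benzylic epoxy alcohol during a long reaction. Fallback: set out from 9 and separate resolution from epoxidation. An immobilised lipase (Candida antarctica lipase B, vinyl acetate, MTBE, 30 °C) should acylate the (R)-alcohol to (R)-1-[3,4-bis(benzyloxy)phenyl]prop-2-en-1-yl acetate F4. Methanolysis (K2CO3, MeOH) gives (R)-1-[3,4-bis(benzyloxy)phenyl]prop-2-en-1-ol F5, and a matched epoxidation under substrate and reagent control (Ti(OiPr)4, L-(+)-DIPT, TBHP, −20 °C) run to full conversion comes back to the route at 10.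

Further compounds

F0 | step 8 | none | none
F1 | step 7 | 5,7,3′,4′-tetra-O-benzyl-(−)-epicatechin 3-O-[3,4,5-tris(benzyloxy)benzoate], (2R,3R) | O=C(O[C@@H]1Cc2c(OCc3ccccc3)cc(OCc3ccccc3)cc2O[C@@H]1c1ccc(OCc2ccccc2)c(OCc2ccccc2)c1)c1cc(OCc2ccccc2)c(OCc2ccccc2)c(OCc2ccccc2)c1
F2 | step 4 | 4-bromo-3,5-bis(benzyloxy)phenol | Oc1cc(OCc2ccccc2)c(Br)c(OCc2ccccc2)c1
F3 | step 4 | 4β-[3-bromo-2,4-bis(benzyloxy)-6-hydroxyphenyl]-5,7,3′,4′-tetra-O-benzyl-(−)-epicatechin 3-O-[3,4,5-tris(benzyloxy)benzoate] (2,3-cis-3,4-trans) | O=C(O[C@@H]1[C@@H](c2c(OCc4ccccc4)c(Br)c(OCc4ccccc4)cc2O)c2c(OCc3ccccc3)cc(OCc3ccccc3)cc2O[C@@H]1c1ccc(OCc2ccccc2)c(OCc2ccccc2)c1)c1cc(OCc2ccccc2)c(OCc2ccccc2)c(OCc2ccccc2)c1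
F4 | step 6 | (R)-1-[3,4-bis(benzyloxy)phenyl]prop-2-en-1-yl acetate | CC(=O)O[C@H](C=C)c1ccc(OCc2ccccc2)c(OCc2ccccc2)c1
F5 | step 6 | (R)-1-[3,4-bis(benzyloxy)phenyl]prop-2-en-1-ol | O[C@H](C=C)c1ccc(OCc2ccccc2)c(OCc2ccccc2)c1
A1 | alternative 1 | triisopropylsilyl ynol ether of (E)-3-(lower-unit 8-yl)-5-(3,4-dibenzyloxyphenyl)pent-4-en-1-yne, lower unit 5,7,3′,4′-tetra-O-benzyl-3′-O-TBS | CC(C)[Si](C(C)C)(C(C)C)OC#C[C@H](c2c(OCc4ccccc4)cc(OCc4ccccc4)c3c2O[C@H](c4ccc(OCc5ccccc5)c(OCc5ccccc5)c4)[C@H](O[Si](C)(C)C(C)(C)C)C3)/C=C/c1ccc(OCc2ccccc2)c(OCc2ccccc2)c1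
A2 | alternative 1 | 3-(benzyloxy)cyclobut-2-en-1-one | O=C1C=C(OCc2ccccc2)C1
A3 | alternative 1 | 5-benzyloxy-3-(triisopropylsilyloxy)-2-[(E)-1-(lower-unit 8-yl)-3-(3,4-dibenzyloxyphenyl)allyl]phenol, lower unit 3′-O-TBS | Oc1cc(OCc2ccccc2)cc(O[Si](C(C)C)(C(C)C)C(C)C)c1[C@H](c2c(OCc4ccccc4)cc(OCc4ccccc4)c3c2O[C@H](c4ccc(OCc5ccccc5)c(OCc5ccccc5)c4)[C@H](O[Si](C)(C)C(C)(C)C)C3)/C=C/c1ccc(OCc2ccccc2)c(OCc2ccccc2)c1
A4 | alternative 2 | perbenzylated diene with upper O3-TBS, vinyl group on C4a′ and 1-methoxyvinyl group on C2′ | CC(C)(C)[Si](C)(C)O[C@@H]1[C@@H](c2c(OCc4ccccc4)cc(OCc4ccccc4)c(C=C)c2O[C@H](c4ccc(OCc5ccccc5)c(OCc5ccccc5)c4)C(OC)=C)c2c(OCc3ccccc3)cc(OCc3ccccc3)cc2O[C@@H]1c1ccc(OCc2ccccc2)c(OCc2ccccc2)c1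
A5 | alternative 2 | perbenzylated dimer with upper O3-TBS and lower unit as 3-methoxy-2H-chromene | CC(C)(C)[Si](C)(C)O[C@@H]1[C@@H](c2c(OCc4ccccc4)cc(OCc4ccccc4)c3c2O[C@H](c4ccc(OCc5ccccc5)c(OCc5ccccc5)c4)C(OC)=C3)c2c(OCc3ccccc3)cc(OCc3ccccc3)cc2O[C@@H]1c1ccc(OCc2ccccc2)c(OCc2ccccc2)c1
A6 | alternative 3 | [2,4-bis(benzyloxy)-6-hydroxyphenyl](lower-unit 8-yl)methanol, lower unit 3′-O-TBS, carbinol configuration not defined | OC(c1c(O)cc(OCc2ccccc2)cc1OCc1ccccc1)c1c(OCc2ccccc2)cc(OCc2ccccc2)c2c1O[C@H](c1ccc(OCc3ccccc3)c(OCc3ccccc3)c1)[C@H](O[Si](C)(C)C(C)(C)C)C2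
A7 | alternative 3 | 3,5-bis(benzyloxy)-6-[(lower-unit 8-yl)methylidene]cyclohexa-2,4-dien-1-one (ortho-quinone methide), lower unit 3′-O-TBS | O=C1C=C(OCc2ccccc2)C=C(OCc2ccccc2)C1=Cc1c(OCc2ccccc2)cc(OCc2ccccc2)c2c1O[C@H](c1ccc(OCc3ccccc3)c(OCc3ccccc3)c1)[C@H](O[Si](C)(C)C(C)(C)C)C2
A8 | alternative 3 | benzyl{(Z)-2-[3,4-bis(benzyloxy)phenyl]ethenyl}dimethylsilane | C[Si](C)(Cc1ccccc1)/C=C\c1ccc(OCc2ccccc2)c(OCc2ccccc2)c1
A9 | alternative 3 | 4β-(lower-unit 8-yl)-3α-(benzyldimethylsilyl)-5,7,3′,4′-tetra-O-benzylflavan, 2,3-cis-3,4-trans, lower unit 3′-O-TBS | C[Si](C)(Cc1ccccc1)[C@@H]1[C@@H](c2c(OCc4ccccc4)cc(OCc4ccccc4)c3c2O[C@H](c4ccc(OCc5ccccc5)c(OCc5ccccc5)c4)[C@H](O[Si](C)(C)C(C)(C)C)C3)c2c(OCc3ccccc3)cc(OCc3ccccc3)cc2O[C@@H]1c1ccc(OCc2ccccc2)c(OCc2ccccc2)c1
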